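**Retrosynthetic overview**
- The ketone C(=O)–CH2 bond is cut into two electrophiles, S-(pyridin-2-yl) 5-formyl-1H-pyrrole-2-carbothioate and 1-iodo-15-methylhexadecane. They are joined by a nickel-catalysed reductive cross-electrophile coupling, a union of two carbons of like polarity with the alkyl carbon reacting as a radical.
- Enabling feature: the ketone carbonyl carbon is bound directly to C2 of the pyrrole ring (ring A), so it is an aroyl carbon with no α-hydrogen on the ring side (no ketene, slow CO loss from the acyl–nickel). Its partner is an unbranched primary CH2 heading a chain of fourteen methylenes, which gives a clean primary radical.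
- The C5 hydroxymethyl group is carried one oxidation level higher, as CHO, which needs no protecting group; it is reduced chemoselectively in the last step.
- Alkyl fragment: C5 + C12, from isopentylmagnesium bromide and 12-bromododecan-1-ol under copper catalysis, then iodination.
- Rings: none is formed; ring A is bought intact as 5-formyl-1H-pyrrole-2-carboxylic acid.

Key step: step 4

Remark: the target has no stereocentre and no stereogenic double bond, so no stereocontrol is required.

Step 1
Reactants: 1 isopentylmagnesium bromide (3-methylbutylmagnesium bromide); 2 12-bromododecan-1-ol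
Product: 5 15-methylhexadecan-1-ol, via bromomagnesium 12-bromododecan-1-olate 3 (not isolated), via bromomagnesium 15-methylhexadecan-1-olate 4 (not isolated)
Conditions: 1 (2.5 equiv), Li2CuCl4 (3 mol%), THF, −10 °C to rt; then 1 M HCl
Reagents that add atoms: none
Why: Kochi-type copper-catalysed cross-coupling of a primary alkyl Grignard reagent with a primary alkyl bromide: the first equivalent of 1 only deprotonates the hydroxyl group, the resulting magnesium alkoxide is inert to the alkylcopper species, and displacement at the unhindered primary C–Br bond has no competing site; no stereocentre is formed.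

Step 2
Reactants: 5 15-methylhexadecan-1-ol
Product: 6 1-iodo-15-methylhexadecane
Conditions: I2 (1.2 equiv), PPh3 (1.2 equiv), imidazole (1.5 equiv), CH2Cl2, 0 °C to rt
Reagents that add atoms: iodine, II
Why: Appel-type iodination, in which the primary alcohol is activated at phosphorus and displaced by iodide in an SN2 step, with no other functional group present; no stereocentre is formed.

Step 3
Reactants: 7 5-formyl-1H-pyrrole-2-carboxylic acid
Product: 8 S-(pyridin-2-yl) 5-formyl-1H-pyrrole-2-carbothioate
Conditions: 2,2'-dipyridyl disulfide (1.2 equiv), PPh3 (1.2 equiv), MeCN/THF, rt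
Reagents that add atoms: 2,2'-dipyridyl disulfide, c1ccc(SSc2ccccn2)nc1
Why: Mukaiyama redox condensation, in which PPh3 and the disulfide activate the carboxyl group at phosphorus under neutral conditions and pyridine-2-thiolate takes up the acyl group, while the formyl group is inert and the N–H of a pyrrole bearing two acyl groups is too weakly nucleophilic to be acylated; no stereocentre is formed.

Step 4
Reactants: 8 S-(pyridin-2-yl) 5-formyl-1H-pyrrole-2-carbothioate (1.3 equiv); 6 1-iodo-15-methylhexadecane
Product: 9 5-(16-methylheptadecanoyl)-1H-pyrrole-2-carbaldehyde
Conditions: NiCl2(dme) (10 mol%), 4,4'-di-tert-butyl-2,2'-bipyridine (11 mol%), Mn powder (3 equiv), DMA, 0 °C to rt; then 1 M HCl work-up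
Reagents that add atoms: none
Why: This is a nickel-catalysed reductive acyl–alkyl cross-electrophile coupling, in which two electrophilic carbons are joined with Mn as the terminal reductant. Zerovalent nickel bearing the bipyridine should insert into the C(acyl)–S bond of 8, helped by the pyridyl nitrogen, to give an aroyl–nickel thiolate of divalent nickel, while a monovalent nickel species abstracts iodine from 6; the free primary 15-methylhexadecyl radical is then captured to give a trivalent acyl(alkyl)nickel that reductively eliminates the ketone, and Mn returns nickel to the low-valent state. The closest known reaction type is the NiCl2(dme)/bipyridine/Mn ketone synthesis from acid chlorides or S-2-pyridyl thioesters and unactivated primary alkyl iodides, together with the nickel-catalysed reductive coupling of aroyl electrophiles with primary alkyl halides. No ring is closed and no stereocentre is formed. The selectivity needed is cross-coupling over alkyl–alkyl and acyl–acyl dimerisation and over decarbonylation: the two electrophiles are activated by different mechanisms (two-electron insertion at the thioester, halogen-atom abstraction at C–I), the acyl carbon sits on the sp2 carbon C2 of ring A (no α-hydrogen, no ketene, a conjugated aroyl–nickel that loses CO slowly), and 8 is used in slight excess. The formyl group and the pyrrole N–H carry no leaving group and are not reduced by Mn at this temperature, so both should pass unchanged.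

Step 5
Reactants: 9 5-(16-methylheptadecanoyl)-1H-pyrrole-2-carbaldehyde
Product: 10 1-[5-(hydroxymethyl)-1H-pyrrol-2-yl]-16-methylheptadecan-1-one
Conditions: NaBH4 (0.4 equiv), THF/MeOH 4:1, −40 °C; then aq. NH4Cl
Reagents that add atoms: none
Why: Chemoselective borohydride reduction of an aldehyde in the presence of a ketone: the formyl carbon is unhindered and more electrophilic than the ketone carbon, which is a vinylogous amide flanked by a long chain and is deactivated further once the formyl acceptor at C5 has become CH2OH, and the low temperature and sub-stoichiometric hydride should hold the reduction at the alcohol stage; no stereocentre is formed.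

**Compound list**
1 | isopentylmagnesium bromide (3-methylbutylmagnesium bromide) | CC(C)CC[Mg]Br | starting material
2 | 12-bromododecan-1-ol | OCCCCCCCCCCCCBr | starting material
3 | bromomagnesium 12-bromododecan-1-olate | BrCCCCCCCCCCCCO[Mg]Br | intermediate
4 | bromomagnesium 15-methylhexadecan-1-olate | CC(C)CCCCCCCCCCCCCCO[Mg]Br | intermediate
5 | 15-methylhexadecan-1-ol | CC(C)CCCCCCCCCCCCCCO | intermediate
6 | 1-iodo-15-methylhexadecane | CC(C)CCCCCCCCCCCCCCI | intermediate
7 | 5-formyl-1H-pyrrole-2-carboxylic acid | O=Cc1ccc(C(=O)O)[nH]1 | starting material
8 | S-(pyridin-2-yl) 5-formyl-1H-pyrrole-2-carbothioate | O=Cc1ccc(C(=O)Sc2ccccn2)[nH]1 | intermediate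
9 | 5-(16-methylheptadecanoyl)-1H-pyrrole-2-carbaldehyde | CC(C)CCCCCCCCCCCCCCC(=O)c1ccc(C=O)[nH]1 | intermediate
10 | 1-[5-(hydroxymethyl)-1H-pyrrol-2-yl]-16-methylheptadecan-1-one | CC(C)CCCCCCCCCCCCCCC(=O)c1ccc(CO)[nH]1 | target

Total step count: 5. Longest linear sequence: 4 steps (steps 1, 2, 4, 5); step 3 is the one-step side branch.

**Steps most likely to fail**

Step 4. The alkyl radical may dimerise or be reduced to the alkane, and the released thiolate may slow the nickel catalyst, so that cross-selectivity and conversion stay low. The fallback sets out from 6 (with 8) and comes back at 9. Zinc insertion (Zn dust activated with 1,2-dibromoethane and TMSCl, LiCl, THF, 40 °C) converts 6 into (15-methylhexadecyl)zinc iodide F1. F1 (2.2 equiv, to allow for the acidic N–H) is then coupled with thioester 8 in a Fukuyama ketone synthesis (PdCl2(PPh3)2 5 mol%, THF/toluene, rt) to give 9. This replaces the reductive union of two electrophiles by a nucleophile–electrophile pairing at the same bond.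

Step 5. Hydride may attack the ketone carbonyl in competition with the formyl group, or the new hydroxyl group may be lost through an azafulvene with further reduction to the methyl compound. The fallback sets out from 7 and comes back at 10, carrying the hydroxymethyl group through the coupling at its final oxidation level.
- Acid 7 is reduced as its sodium carboxylate (NaBH4, aq. NaOH, 0 °C; acidification to pH 4) to 5-(hydroxymethyl)-1H-pyrrole-2-carboxylic acid F2.
- TBSCl (2.3 equiv) and imidazole in DMF give tert-butyldimethylsilyl 5-({[tert-butyl(dimethyl)silyl]oxy}methyl)-1H-pyrrole-2-carboxylate F3, which is not isolated.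
- K2CO3 in aqueous MeOH/THF cleaves the silyl ester of F3 to 5-({[tert-butyl(dimethyl)silyl]oxy}methyl)-1H-pyrrole-2-carboxylic acid F4.
- 2,2'-Dipyridyl disulfide and PPh3 give S-(pyridin-2-yl) 5-({[tert-butyl(dimethyl)silyl]oxy}methyl)-1H-pyrrole-2-carbothioate F5.
- Coupling of F5 with 6 under the conditions of step 4 gives 1-[5-({[tert-butyl(dimethyl)silyl]oxy}methyl)-1H-pyrrol-2-yl]-16-methylheptadecan-1-one F6.
- TBAF in THF at 0 °C releases 10.

Step 3. Activation of the poorly soluble acid may stay incomplete, and the activated ester may hydrolyse during isolation. The fallback sets out from 7 and comes back at 9, bypassing 8. Oxalyl chloride with catalytic DMF in CH2Cl2 (0 °C to rt) converts 7 into 5-formyl-1H-pyrrole-2-carbonyl chloride F7. F7 is used crude, without chromatography, in the nickel-catalysed reductive coupling with 6 (NiCl2(dme), 4,4'-di-tert-butyl-2,2'-bipyridine, Mn, DMA, 0 °C), for which acid chlorides are the parent acyl partners.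

Further compounds
F1 | step 4 | (15-methylhexadecyl)zinc iodide | CC(C)CCCCCCCCCCCCCC[Zn]I
F2 | step 5 | 5-(hydroxymethyl)-1H-pyrrole-2-carboxylic acid | OCc1ccc(C(=O)O)[nH]1
F3 | step 5 | tert-butyldimethylsilyl 5-({[tert-butyl(dimethyl)silyl]oxy}methyl)-1H-pyrrole-2-carboxylate | CC(C)(C)[Si](C)(C)OCc1ccc(C(=O)O[Si](C)(C)C(C)(C)C)[nH]1
F4 | step 5 | 5-({[tert-butyl(dimethyl)silyl]oxy}methyl)-1H-pyrrole-2-carboxylic acid | CC(C)(C)[Si](C)(C)OCc1ccc(C(=O)O)[nH]1
F5 | step 5 | S-(pyridin-2-yl) 5-({[tert-butyl(dimethyl)silyl]oxy}methyl)-1H-pyrrole-2-carbothioate | CC(C)(C)[Si](C)(C)OCc1ccc(C(=O)Sc2ccccn2)[nH]1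
F6 | step 5 | 1-[5-({[tert-butyl(dimethyl)silyl]oxy}methyl)-1H-pyrrol-2-yl]-16-methylheptadecan-1-one | CC(C)CCCCCCCCCCCCCCC(=O)c1ccc(CO[Si](C)(C)C(C)(C)C)[nH]1
F7 | step 3 | 5-formyl-1H-pyrrole-2-carbonyl chloride | O=Cc1ccc(C(=O)Cl)[nH]1
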